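Assumption: rings are lettered A to G from the 2,4,6-trihydroxyphenyl end, and in each ring C1 is the carbon whose ether oxygen points towards ring A; the catalogue number is taken to mean exactly the achiral structure of the SMILES.

## Analysis of the target

The target (33) is a linear chain of seven benzene rings joined by six diaryl ether oxygens, C42H30O24, with eighteen free phenolic hydroxyls and no other functional group. It has no stereocentre and no ring besides the seven arenes, so the whole problem is the placement of twenty-four oxygen atoms. Ring A is 2,4,6-trihydroxyphenyl and ring G 3,4,5-trihydroxyphenyl; rings B and F carry ether oxygens at C1 and C5 and hydroxyls at C3 and C4; rings C and E carry ether oxygens at the adjacent carbons C1 and C6 and hydroxyls at C3, C4 and C5; ring D carries ether oxygens at C1 and C4 and hydroxyls at C3 and C5. The free polyphenol is oxidised by air as soon as base is present, so every hydroxyl travels as an ether and is released only in the last step. The difficulty is that all rings are electron-rich: no ether bond can be made by nucleophilic aromatic substitution on the rings as they stand, and copper couplings of hindered, electron-rich partners are unreliable. The route rests on one feature: in ring F the C4 hydroxyl is para to the ether carbon C1 and ortho to the ether carbon C5, the same holds in ring B, and in ring D the C4 oxygen is para to C1. A formyl group at C4 of these rings can therefore activate fluorides at C1 and C5 and afterwards be exchanged for the C4 oxygen.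

## Retrosynthetic reasoning

33 from 32. The eighteen O-methyl bonds are cut last. Methyl is the only permanent protecting group because it survives carbonate, alkoxide, acidic peroxide, organolithium, hydrogenolysis and copper. The price is one demanding Lewis-acid deprotection at the end.

32 from 31 and 14. The ether bond between C4 of ring D and C1 of ring E is cut. This is the one bond the formyl device does not reach in few steps, because ring E is used as a simple nucleophile through its C6 oxygen and keeps only a bromide at C1. The cut lies near the middle of the chain and gives a four-ring phenol (31) and a three-ring bromide (14). The forward reaction is a copper-mediated coupling of a doubly ortho-methoxylated phenol with an ortho-aryloxy aryl bromide.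

14 from 13 from 11. The methyl ether at C4 of ring F is cut, and the C4 oxygen of ring F is traced back to the formyl carbon of 11 by a Dakin oxidation. The aldehyde thus disappears after it has done its work as an acceptor.

11 from 4, 8 and 9. Both ether bonds of ring F are cut, C1–O towards ring E and C5–O towards ring G. The three components are the ring E bromophenol 4, the difluoro aldehyde 8 and the ring G phenol 9. The forward reaction has to replace the para fluoride of 8 by the phenoxide of 4 and only then the ortho fluoride by the phenoxide of 9, and it has to leave the bromide of 4 alone.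

4 from 3 from 1, and 8 from 7 from 5. The bromine of 4 is removed (ortho bromination of a phenol) and the hydroxyl of 3 is traced to the formyl group of 1. The methyl group of 8 is removed and the formyl group of 7 is traced to an ortho formylation of the symmetric phenol 5, in which the two ortho positions are equivalent.

31 from 29 from 27 and 8. The free C4 hydroxyl of ring D again comes from a formyl group. In 29 the ether bond between C1 of ring D and C6 of ring C is cut, together with one methoxy C–O bond, so that ring D comes from the same aldehyde 8: its para fluoride is replaced by the phenoxide of 27 and its ortho fluoride by a methoxy group. The phenol needed for the copper coupling is thereby unmasked only one step before it is used.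

27 from 26 from 25 from 23, and 23 from 8, 21 and 18. A benzyl group on the C6 oxygen of ring C is removed, then the methyl ether and the formyl-derived oxygen at C4 of ring B as before. In 23 both ether bonds of ring B are cut, as in ring F: the hindered ring A phenol 21 takes the para position of 8 and the ring C phenol 18 the ortho position.

18 from 15 from 4, and 21 from 19. Ring C has the same substitution as ring E, so it is taken from the same bromophenol 4: the hydroxyl is benzylated and the bromide is exchanged for hydroxyl. The ring A phenol 21 comes from the aldehyde 19 by Dakin oxidation.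

## Alternatives that were turned down

Alternative 1: Ring B itself is disconnected at C1–C2 and C5–C6 (and C4–C5 in the ring closure), leading to the ethynyl ether of ring A, A2, and a 3,4-dialkoxycyclobutenone, A3.
- Forward key step: heating opens A3 to a vinylketene, which adds to the triple bond of A2. The resulting vinylcyclobutenone opens again, the dienylketene closes by six-electron electrocyclisation and tautomerises to the phenol A1 (Danheiser benzannulation).
- For it: the A–B ether to the doubly ortho-substituted ring A exists before ring B is formed. The polarity of ketene and ynol ether fixes all four oxygens of ring B with no competition between two leaving groups. A1 has its C5 hydroxyl free. On regiochemical certainty within ring B this alternative is stronger than the chosen route.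
- Against it: A2 must be made from a hindered, oxidisable phenol by a haloalkenyl ether and elimination sequence and is heat-sensitive. A3, with an alkoxy group on its sp3 carbon, is not a routine cyclobutenone and costs several steps. The benzannulation forms one ring and no ether bond.
- Comparison: the C5 hydroxyl of A1 must still be joined to ring C, which can only be a nucleophile, so that bond falls to a copper coupling with a doubly ortho-substituted, electron-rich halide. The chosen strategy gives both ether bonds of ring B in one flask from stable phenols and needs one copper coupling in the whole synthesis.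

Alternative 2: Ring A is built. The two bonds between the ester carbons of the aryloxymalonate A5 and the methylene carbons of the oxo diester A6 are cut; A5 already holds the A–B ether oxygen on the future C1 of ring A.
- Forward key step: NaOMe takes A5 and A6 through two Claisen condensations to the phloroglucinol diester A4.
- For it: the hindered A–B ether is made by simple alkylation at an sp3 carbon without a metal, which equals the chosen route on that bond. The three ring A hydroxyls come out free.
- Against it: ring A is the one ring that needs no synthesis, since 21 is one step from 19. A4 needs ester hydrolysis, double decarboxylation and methylation to reach the same stage. Under methoxide A5 is deprotonated at its acidic C–H and is then a poor acylating agent, while A6 condenses with itself.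
- Comparison: the bromide at C5 of ring B in A4 postpones the B–C bond to a copper coupling next to a methoxy group. A de novo ring synthesis is spent where none is needed, and the difficult bonds stay untouched.

Alternative 3: Ring C is built from the four carbons of dimethyl squarate A8 and a two-carbon alkenyl unit. The C6–C1 bond, formed by electrocyclisation, and the C2–C3 bond, formed by adding an alkenyllithium to A8, are cut; the alkenyl unit is a 2-aryloxyvinyl anion carrying rings A and B.
- Forward key step: the adduct, after O-methylation, is the cyclobutenone A9. Thermolysis opens it to a dienylketene, and electrocyclisation and tautomerisation give A7, which is the same compound as 27.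
- For it: the most heavily substituted ring type is made with all five substituents in defined positions. The C6 hydroxyl results free without protecting-group steps, where the chosen route needs steps 8, 9 and 14. On this point the alternative is at least as strong.
- Against it: the vinyl anion must be made from an AB phenol through a 2-halovinyl aryl ether and can lose aryloxide by beta-elimination. That AB phenol still needs its own ether chemistry. The tertiary alkoxide must be methylated on a base-sensitive adduct.
- Comparison: the sequence forms no diaryl ether bond and does not help with ring E, which needs a bromide. The chosen route reaches 27 with the same aldehyde 8 that also serves rings F and D, so one reaction type delivers five of the six ether bonds.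

Key step: step 5

## Route

Step 1
Reactants: 1 2,3,4-trimethoxybenzaldehyde
Product: 3 2,3,4-trimethoxyphenol, via 2,3,4-trimethoxyphenyl formate 2 (not isolated)
Conditions: 30% aq. H2O2, cat. H2SO4, MeOH, rt
Reagents that add atoms: hydrogen peroxide, OO
Why: Acid-catalysed Dakin oxidation: hydrogen peroxide adds to the protonated aldehyde, the electron-rich aryl group migrates to oxygen as in a Baeyer–Villiger reaction, and methanol cleaves the formate 2 in the same flask. The acidic variant is used because there is no free ortho or para hydroxyl.

Step 2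
Reactants: 3 2,3,4-trimethoxyphenol
Product: 4 6-bromo-2,3,4-trimethoxyphenol
Conditions: NBS, cat. i-Pr2NH, CH2Cl2, 0 °C
Reagents that add atoms: N-bromosuccinimide, O=C1CCC(=O)N1Br
Why: Electrophilic aromatic bromination ortho to a phenol whose para position is blocked. The amine-catalysed NBS protocol delivers bromine through a hydrogen-bonded N-bromoamine to the only free ortho carbon, C6, which is also para to the C3 methoxy group.

Step 3
Reactants: 5 3,5-difluorophenol
Product: 7 2,4-difluoro-6-hydroxybenzaldehyde, via 3,5-difluoro-2-(hydroxymethyl)phenol 6 (not isolated)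
Conditions: MgCl2, Et3N, (CH2O)n, MeCN, reflux; then aq. HCl
Reagents that add atoms: paraformaldehyde (reacts as formaldehyde), C=O
Why: Magnesium-mediated ortho-formylation (Casnati–Skattebøl): the magnesium phenoxide delivers formaldehyde to the ortho carbon, and a second formaldehyde oxidises the benzylic alkoxide of 6 by hydride transfer. The two ortho positions of 5 are equivalent, so only one aldehyde can form.

Step 4
Reactants: 7 2,4-difluoro-6-hydroxybenzaldehyde
Product: 8 2,4-difluoro-6-methoxybenzaldehyde
Conditions: MeI, K2CO3, DMF, rt
Reagents that add atoms: iodomethane, CI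
Why: Williamson O-methylation of a phenol. At room temperature the chelated, weakly nucleophilic phenoxide should not attack the fluorides of a second molecule.

Step 5
Reactants: 4 6-bromo-2,3,4-trimethoxyphenol; 8 2,4-difluoro-6-methoxybenzaldehyde; 9 3,4,5-trimethoxyphenol
Product: 11 4-(6-bromo-2,3,4-trimethoxyphenoxy)-2-methoxy-6-(3,4,5-trimethoxyphenoxy)benzaldehyde, via para-monoether fluoroaldehyde 10 (not isolated)
Conditions: 4 (1.0 equiv), K2CO3, DMSO, 50 °C; then 9, 110 °C
Reagents that add atoms: none
Why: Both ether bonds form by addition–elimination: the phenoxide adds to the fluorine-bearing carbon, the negative charge of the Meisenheimer anion is taken up by the formyl oxygen, and fluoride leaves. The closest known reaction type is displacement of fluoride from 2- and 4-fluorobenzaldehydes by phenoxides under carbonate in dipolar aprotic solvents, including stepwise replacement of two fluorides. No ring is closed and no stereocentre is formed; the step makes the ring E–O–ring F bond at C1 and the ring F–O–ring G bond at C5 of ring F. The selectivity needed is substitution of the para fluoride before the ortho one. The phenoxide of 4 is flanked by bromine and methoxy and is added first, without excess and at moderate temperature, so it should go to the open para carbon and not to the ortho carbon shielded by the formyl group. The methoxy group of 8 is meta to both fluorines and does not donate to either reacting carbon. The aryloxy group para to the aldehyde in 10 lowers the electrophilicity enough to stop a second attack by the hindered phenoxide, and the small phenoxide of 9 then replaces the ortho fluoride on heating. The ring E bromide sits on an electron-rich ring without an acceptor, is inert to this substitution and remains as the handle for ring D.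

Step 6
Reactants: 11 4-(6-bromo-2,3,4-trimethoxyphenoxy)-2-methoxy-6-(3,4,5-trimethoxyphenoxy)benzaldehyde
Product: 13 4-(6-bromo-2,3,4-trimethoxyphenoxy)-2-methoxy-6-(3,4,5-trimethoxyphenoxy)phenol, via aryl formate 12 (not isolated)
Conditions: 30% aq. H2O2, cat. H2SO4, MeOH/CH2Cl2, rt
Reagents that add atoms: hydrogen peroxide, OO
Why: Acid-catalysed Dakin oxidation. The migrating aryl group has oxygen on both ortho carbons and on the para carbon, which favours aryl over hydride migration. The aryl bromide and the diaryl ethers are inert to dilute acidic peroxide.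

Step 7
Reactants: 13 4-(6-bromo-2,3,4-trimethoxyphenoxy)-2-methoxy-6-(3,4,5-trimethoxyphenoxy)phenol
Product: 14 1-bromo-2-[3,4-dimethoxy-5-(3,4,5-trimethoxyphenoxy)phenoxy]-3,4,5-trimethoxybenzene (EFG bromide)
Conditions: MeI, K2CO3, DMF, rt to 40 °C
Reagents that add atoms: iodomethane, CI
Why: Williamson methylation. Iodomethane is small enough for a phenoxide flanked by methoxy and aryloxy groups.

Step 8
Reactants: 4 6-bromo-2,3,4-trimethoxyphenol
Product: 15 2-(benzyloxy)-1-bromo-3,4,5-trimethoxybenzene
Conditions: BnBr, K2CO3, DMF, rt
Reagents that add atoms: benzyl bromide, BrCc1ccccc1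
Why: Williamson benzylation. Benzyl is chosen because it can later be removed by hydrogenolysis while all methyl ethers stay.

Step 9
Reactants: 15 2-(benzyloxy)-1-bromo-3,4,5-trimethoxybenzene
Product: 18 2-(benzyloxy)-3,4,5-trimethoxyphenol, via aryllithium 16 (not isolated), via dimethyl arylboronate 17 (not isolated)
Conditions: n-BuLi, THF, −78 °C; B(OMe)3, −78 °C to rt; then 30% aq. H2O2, aq. NaOH, 0 °C to rt
Reagents that add atoms: hydrogen peroxide, OO
Why: Bromine–lithium exchange, borylation of the aryllithium, and oxidation of the arylboronate by hydroperoxide with 1,2-shift of the aryl group from boron to oxygen. At −78 °C the aryllithium is trapped before it can deprotonate the benzylic position.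

Step 10
Reactants: 19 2,4,6-trimethoxybenzaldehyde
Product: 21 2,4,6-trimethoxyphenol, via 2,4,6-trimethoxyphenyl formate 20 (not isolated)
Conditions: 30% aq. H2O2, cat. H2SO4, MeOH, rt
Reagents that add atoms: hydrogen peroxide, OO
Why: Acid-catalysed Dakin oxidation as in step 1; the 2,4,6-trioxygenated aryl group migrates very readily.

Step 11
Reactants: 8 2,4-difluoro-6-methoxybenzaldehyde; 21 2,4,6-trimethoxyphenol; 18 2-(benzyloxy)-3,4,5-trimethoxyphenol
Product: 23 2-[2-(benzyloxy)-3,4,5-trimethoxyphenoxy]-6-methoxy-4-(2,4,6-trimethoxyphenoxy)benzaldehyde, via para-monoether fluoroaldehyde 22 (not isolated)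
Conditions: 21 (1.0 equiv), K2CO3, DMSO, 50 °C (degassed); then 18, 110–120 °C
Reagents that add atoms: none
Why: Sequential nucleophilic aromatic substitution as in step 5, here forming both ether bonds of ring B. The phenoxide of 21, with two ortho methoxy groups, takes the para fluoride first; the phenoxide of 18, with one ortho substituent, replaces the ortho fluoride of 22 at higher temperature.

Step 12
Reactants: 23 2-[2-(benzyloxy)-3,4,5-trimethoxyphenoxy]-6-methoxy-4-(2,4,6-trimethoxyphenoxy)benzaldehyde
Product: 25 2-[2-(benzyloxy)-3,4,5-trimethoxyphenoxy]-6-methoxy-4-(2,4,6-trimethoxyphenoxy)phenol, via aryl formate 24 (not isolated)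
Conditions: 30% aq. H2O2, cat. H2SO4, MeOH/CH2Cl2, rt
Reagents that add atoms: hydrogen peroxide, OO
Why: Acid-catalysed Dakin oxidation of a 2,4,6-trioxygenated benzaldehyde. The benzyl ether and the methyl ethers are stable to these conditions.

Step 13
Reactants: 25 2-[2-(benzyloxy)-3,4,5-trimethoxyphenoxy]-6-methoxy-4-(2,4,6-trimethoxyphenoxy)phenol
Product: 26 2-(benzyloxy)-1-[2,3-dimethoxy-5-(2,4,6-trimethoxyphenoxy)phenoxy]-3,4,5-trimethoxybenzene
Conditions: MeI, K2CO3, DMF, rt to 40 °C
Reagents that add atoms: iodomethane, CI
Why: Williamson methylation of the new ring B phenol, which fixes the C4 oxygen of ring B as a methyl ether before the benzyl group is removed.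

Step 14
Reactants: 26 2-(benzyloxy)-1-[2,3-dimethoxy-5-(2,4,6-trimethoxyphenoxy)phenoxy]-3,4,5-trimethoxybenzene
Product: 27 6-[2,3-dimethoxy-5-(2,4,6-trimethoxyphenoxy)phenoxy]-2,3,4-trimethoxyphenol (ABC phenol)
Conditions: H2 (1 atm), 10% Pd/C, EtOAc/MeOH, rt
Reagents that add atoms: none
Why: Hydrogenolysis of a benzyl aryl ether. The substrate has no halogen or other reducible group, and diaryl and methyl ethers are untouched.

Step 15
Reactants: 27 6-[2,3-dimethoxy-5-(2,4,6-trimethoxyphenoxy)phenoxy]-2,3,4-trimethoxyphenol; 8 2,4-difluoro-6-methoxybenzaldehyde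
Product: 29 4-{6-[2,3-dimethoxy-5-(2,4,6-trimethoxyphenoxy)phenoxy]-2,3,4-trimethoxyphenoxy}-2,6-dimethoxybenzaldehyde, via para-monoether fluoroaldehyde 28 (not isolated)
Conditions: K2CO3, DMSO, 60 °C; then NaOMe, MeOH, 60–70 °C
Reagents that add atoms: sodium methoxide, C[O-].[Na+]
Why: Two nucleophilic aromatic substitutions on the aldehyde-activated ring: the hindered phenoxide of 27 takes the para fluoride, then methoxide replaces the ortho fluoride of 28. Methoxide should add faster to the fluorine-bearing carbon than to the aryloxy-bearing carbon, so the new ring C–O–ring D ether should stay intact.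

Step 16
Reactants: 29 4-{6-[2,3-dimethoxy-5-(2,4,6-trimethoxyphenoxy)phenoxy]-2,3,4-trimethoxyphenoxy}-2,6-dimethoxybenzaldehyde
Product: 31 4-{6-[2,3-dimethoxy-5-(2,4,6-trimethoxyphenoxy)phenoxy]-2,3,4-trimethoxyphenoxy}-2,6-dimethoxyphenol (ABCD phenol), via aryl formate 30 (not isolated)
Conditions: 30% aq. H2O2, cat. H2SO4, MeOH/CH2Cl2, 0 °C to rt; work-up under argon
Reagents that add atoms: hydrogen peroxide, OO
Why: Acid-catalysed Dakin oxidation, which turns the acceptor of ring D into the C4 hydroxyl needed for the coupling. The electron-rich phenol is used directly in step 17.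

Step 17
Reactants: 31 ABCD phenol; 14 EFG bromide
Product: 32 octadeca-O-methyl ether of the target (all eighteen hydroxyls as OMe)
Conditions: CuI (30 mol %), picolinic acid (60 mol %), K3PO4, DMSO, 110 °C, argon
Reagents that add atoms: none
Why: Ullmann-type diaryl ether synthesis: the copper phenoxide of 31 reacts with the aryl bromide by oxidative addition and reductive elimination. The picolinate ligand is the one suited to ortho-substituted phenols and ortho-substituted aryl halides; no other halide or free hydroxyl is present.

Step 18
Reactants: 32 octadeca-O-methyl ether of the target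
Product: 33 2-[3-[2-[4-[2-[3,4-dihydroxy-5-(3,4,5-trihydroxyphenoxy)phenoxy]-3,4,5-trihydroxyphenoxy]-3,5-dihydroxyphenoxy]-3,4,5-trihydroxyphenoxy]-4,5-dihydroxyphenoxy]benzene-1,3,5-triol (CNP0137585.0)
Conditions: BBr3 (large excess), CH2Cl2, −78 °C to rt; then H2O, 0 °C; isolation under argon, reversed-phase chromatography
Reagents that add atoms: none
Why: Lewis-acid demethylation: BBr3 binds each methoxy oxygen and bromide attacks the methyl carbon (SN2), while the aryl–oxygen bonds of the diaryl ethers are not attacked. The aryloxyboron bromides formed are a mixture, not a single compound, and are hydrolysed on work-up.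

## Compound list

1 | 2,3,4-trimethoxybenzaldehyde | COc1ccc(C=O)c(OC)c1OC | starting material
2 | 2,3,4-trimethoxyphenyl formate | O=COc1ccc(OC)c(OC)c1OC | intermediate
3 | 2,3,4-trimethoxyphenol | Oc1ccc(OC)c(OC)c1OC | intermediate
4 | 6-bromo-2,3,4-trimethoxyphenol | Oc1c(Br)cc(OC)c(OC)c1OC | intermediate
5 | 3,5-difluorophenol | Oc1cc(F)cc(F)c1 | starting material
6 | 3,5-difluoro-2-(hydroxymethyl)phenol | OCc1c(O)cc(F)cc1F | intermediate
7 | 2,4-difluoro-6-hydroxybenzaldehyde | O=Cc1c(O)cc(F)cc1F | intermediate
8 | 2,4-difluoro-6-methoxybenzaldehyde | COc1cc(F)cc(F)c1C=O | intermediate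
9 | 3,4,5-trimethoxyphenol | COc1cc(O)cc(OC)c1OC | starting material
10 | 4-(6-bromo-2,3,4-trimethoxyphenoxy)-2-fluoro-6-methoxybenzaldehyde | O=Cc1c(F)cc(Oc2c(Br)cc(OC)c(OC)c2OC)cc1OC | intermediate
11 | 4-(6-bromo-2,3,4-trimethoxyphenoxy)-2-methoxy-6-(3,4,5-trimethoxyphenoxy)benzaldehyde | O=Cc1c(OC)cc(Oc2c(Br)cc(OC)c(OC)c2OC)cc1Oc1cc(OC)c(OC)c(OC)c1 | intermediate
12 | 4-(6-bromo-2,3,4-trimethoxyphenoxy)-2-methoxy-6-(3,4,5-trimethoxyphenoxy)phenyl formate | O=COc1c(OC)cc(Oc2c(Br)cc(OC)c(OC)c2OC)cc1Oc1cc(OC)c(OC)c(OC)c1 | intermediate
13 | 4-(6-bromo-2,3,4-trimethoxyphenoxy)-2-methoxy-6-(3,4,5-trimethoxyphenoxy)phenol | Oc1c(OC)cc(Oc2c(Br)cc(OC)c(OC)c2OC)cc1Oc1cc(OC)c(OC)c(OC)c1 | intermediate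
14 | 1-bromo-2-[3,4-dimethoxy-5-(3,4,5-trimethoxyphenoxy)phenoxy]-3,4,5-trimethoxybenzene (EFG bromide) | COc1c(OC)cc(Oc2c(Br)cc(OC)c(OC)c2OC)cc1Oc1cc(OC)c(OC)c(OC)c1 | intermediate
15 | 2-(benzyloxy)-1-bromo-3,4,5-trimethoxybenzene | Brc1cc(OC)c(OC)c(OC)c1OCc1ccccc1 | intermediate
16 | [2-(benzyloxy)-3,4,5-trimethoxyphenyl]lithium | [Li]c1cc(OC)c(OC)c(OC)c1OCc1ccccc1 | intermediate
17 | dimethyl [2-(benzyloxy)-3,4,5-trimethoxyphenyl]boronate | COB(OC)c1cc(OC)c(OC)c(OC)c1OCc1ccccc1 | intermediate
18 | 2-(benzyloxy)-3,4,5-trimethoxyphenol | Oc1cc(OC)c(OC)c(OC)c1OCc1ccccc1 | intermediate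
19 | 2,4,6-trimethoxybenzaldehyde | COc1cc(OC)c(C=O)c(OC)c1 | starting material
20 | 2,4,6-trimethoxyphenyl formate | O=COc1c(OC)cc(OC)cc1OC | intermediate
21 | 2,4,6-trimethoxyphenol | Oc1c(OC)cc(OC)cc1OC | intermediate
22 | 2-fluoro-6-methoxy-4-(2,4,6-trimethoxyphenoxy)benzaldehyde | O=Cc1c(F)cc(Oc2c(OC)cc(OC)cc2OC)cc1OC | intermediate
23 | 2-[2-(benzyloxy)-3,4,5-trimethoxyphenoxy]-6-methoxy-4-(2,4,6-trimethoxyphenoxy)benzaldehyde | O=Cc1c(OC)cc(Oc2c(OC)cc(OC)cc2OC)cc1Oc1cc(OC)c(OC)c(OC)c1OCc1ccccc1 | intermediate
24 | 2-[2-(benzyloxy)-3,4,5-trimethoxyphenoxy]-6-methoxy-4-(2,4,6-trimethoxyphenoxy)phenyl formate | O=COc1c(OC)cc(Oc2c(OC)cc(OC)cc2OC)cc1Oc1cc(OC)c(OC)c(OC)c1OCc1ccccc1 | intermediate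
25 | 2-[2-(benzyloxy)-3,4,5-trimethoxyphenoxy]-6-methoxy-4-(2,4,6-trimethoxyphenoxy)phenol | Oc1c(OC)cc(Oc2c(OC)cc(OC)cc2OC)cc1Oc1cc(OC)c(OC)c(OC)c1OCc1ccccc1 | intermediate
26 | 2-(benzyloxy)-1-[2,3-dimethoxy-5-(2,4,6-trimethoxyphenoxy)phenoxy]-3,4,5-trimethoxybenzene | COc1c(OC)cc(Oc2c(OC)cc(OC)cc2OC)cc1Oc1cc(OC)c(OC)c(OC)c1OCc1ccccc1 | intermediate
27 | 6-[2,3-dimethoxy-5-(2,4,6-trimethoxyphenoxy)phenoxy]-2,3,4-trimethoxyphenol (ABC phenol) | COc1c(OC)cc(Oc2c(OC)cc(OC)cc2OC)cc1Oc1cc(OC)c(OC)c(OC)c1O | intermediate
28 | 4-{6-[2,3-dimethoxy-5-(2,4,6-trimethoxyphenoxy)phenoxy]-2,3,4-trimethoxyphenoxy}-2-fluoro-6-methoxybenzaldehyde | O=Cc1c(F)cc(Oc2c(OC)c(OC)c(OC)cc2Oc2cc(Oc3c(OC)cc(OC)cc3OC)cc(OC)c2OC)cc1OC | intermediate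
29 | 4-{6-[2,3-dimethoxy-5-(2,4,6-trimethoxyphenoxy)phenoxy]-2,3,4-trimethoxyphenoxy}-2,6-dimethoxybenzaldehyde | O=Cc1c(OC)cc(Oc2c(OC)c(OC)c(OC)cc2Oc2cc(Oc3c(OC)cc(OC)cc3OC)cc(OC)c2OC)cc1OC | intermediate
30 | 4-{6-[2,3-dimethoxy-5-(2,4,6-trimethoxyphenoxy)phenoxy]-2,3,4-trimethoxyphenoxy}-2,6-dimethoxyphenyl formate | O=COc1c(OC)cc(Oc2c(OC)c(OC)c(OC)cc2Oc2cc(Oc3c(OC)cc(OC)cc3OC)cc(OC)c2OC)cc1OC | intermediate
31 | 4-{6-[2,3-dimethoxy-5-(2,4,6-trimethoxyphenoxy)phenoxy]-2,3,4-trimethoxyphenoxy}-2,6-dimethoxyphenol (ABCD phenol) | Oc1c(OC)cc(Oc2c(OC)c(OC)c(OC)cc2Oc2cc(Oc3c(OC)cc(OC)cc3OC)cc(OC)c2OC)cc1OC | intermediate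
32 | octadeca-O-methyl ether of the target | COc1cc(OC)c(Oc2cc(OC)c(OC)c(Oc3cc(OC)c(OC)c(OC)c3Oc3cc(OC)c(Oc4cc(OC)c(OC)c(OC)c4Oc4cc(OC)c(OC)c(Oc5cc(OC)c(OC)c(OC)c5)c4)c(OC)c3)c2)c(OC)c1 | intermediate
33 | 2-[3-[2-[4-[2-[3,4-dihydroxy-5-(3,4,5-trihydroxyphenoxy)phenoxy]-3,4,5-trihydroxyphenoxy]-3,5-dihydroxyphenoxy]-3,4,5-trihydroxyphenoxy]-4,5-dihydroxyphenoxy]benzene-1,3,5-triol (CNP0137585.0) | Oc1cc(O)c(Oc2cc(O)c(O)c(Oc3cc(O)c(O)c(O)c3Oc3cc(O)c(Oc4cc(O)c(O)c(O)c4Oc4cc(O)c(O)c(Oc5cc(O)c(O)c(O)c5)c4)c(O)c3)c2)c(O)c1 | target

## Step count and risks

Total step count: 18. Longest linear sequence: 12 steps (steps 1, 2, 8, 9, 11, 12, 13, 14, 15, 16, 17, 18).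

Step 5 (key step). The most likely failure is loss of regiocontrol in the first substitution: attack of the ring E phenoxide at the ortho fluoride, helped by coordination of the cation to the formyl oxygen, or a second substitution by the same phenoxide. In a one-pot procedure either would carry isomers forward. The fallback fixes the para ether by a reaction that has no choice of position. It sets out from 4 and returns at 11. Commercial 4-bromo-2,6-difluorobenzaldehyde, whose two fluorides are equivalent, would be treated with one equivalent of NaOMe in MeOH to give 4-bromo-2-fluoro-6-methoxybenzaldehyde F1. Miyaura borylation of F1 with bis(pinacolato)diboron (PdCl2(dppf), KOAc, dioxane, 80 °C) would give 2-fluoro-6-methoxy-4-(4,4,5,5-tetramethyl-1,3,2-dioxaborolan-2-yl)benzaldehyde F2. Chan–Lam–Evans coupling of F2 with 4 (Cu(OAc)2, pyridine, B(OH)3 as additive for the pinacol ester, 4 Å molecular sieves, MeCN, dry air, rt to 40 °C) should give 10 as an isolated compound; the electron-rich aryl bromide of 4 is not activated under divalent copper at this temperature. Substitution of the remaining ortho fluoride of 10 by 9 (K2CO3, DMSO, 110 °C) would then give 11. The analogous double substitution that builds ring B carries the same risk and would be answered the same way.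

Step 17. Slow oxidative addition of the electron-rich, ortho-substituted bromide combined with the hindered phenoxide may let protodebromination of 14 and oxidative decay of the phenoxide of 31 outrun the coupling. The fallback reverses the polarity of ring E. It sets out from 14 and returns at 32. Bromine–lithium exchange (n-BuLi, THF, −78 °C), B(Oi-Pr)3 and mild aqueous acid would give {2-[3,4-dimethoxy-5-(3,4,5-trimethoxyphenoxy)phenoxy]-3,4,5-trimethoxyphenyl}boronic acid F3. Chan–Lam–Evans coupling of F3 with 31 (stoichiometric Cu(OAc)2, pyridine, 4 Å molecular sieves, CH2Cl2, dry air, rt) should form the same ether by transmetalation and reductive elimination at room temperature.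

Step 18. Incomplete cleavage of eighteen methyl ethers, acid-induced cleavage of the ether at the phloroglucinol-type ring A during the quench, and air oxidation on isolation may leave an inseparable mixture of polyphenols. The fallback isolates the product as a stable derivative. It sets out from 32 and returns at 33. After the BBr3 treatment the crude phenol mixture would be acetylated without isolation (Ac2O, pyridine) to the octadecaacetate of 33 F4, which can be purified on silica and freed from partly methylated material. Acid-catalysed methanolysis of F4 with HCl generated from AcCl in MeOH (argon, rt) should then release 33 without any basic medium.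

Step 2. Bromination may occur at C5 (ortho to the C4 methoxy, para to the C2 methoxy) instead of C6, or twice, because both free positions are activated. The fallback uses directed metalation. It sets out from 3 and returns at 4. Carbamoylation (NaH, ClC(O)NEt2, THF) would give 2,3,4-trimethoxyphenyl N,N-diethylcarbamate F5. Ortho-lithiation of F5 at the only carbon next to the carbamate (s-BuLi, TMEDA, THF, −78 °C) and quenching with BrCCl2CCl2Br would give 6-bromo-2,3,4-trimethoxyphenyl N,N-diethylcarbamate F6. Hydrolysis of F6 with KOH in EtOH/H2O at reflux would then give 4.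

Step 15. The hindered ABC phenoxide may substitute slowly, and in the second stage methoxide may exchange with the para aryloxy group and release 27 again. The fallback avoids methoxide altogether. It sets out from 27 and returns at 29. Copper-catalysed coupling of 27 with commercial 4-bromo-2,6-dimethoxybenzaldehyde (CuI, picolinic acid, K3PO4, DMSO, 90 °C) would give 29 directly; this bromide is activated by the para formyl group and already holds both methoxy groups.

## Further compounds

F1 | step 5 | 4-bromo-2-fluoro-6-methoxybenzaldehyde | O=Cc1c(F)cc(Br)cc1OC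
F2 | step 5 | 2-fluoro-6-methoxy-4-(4,4,5,5-tetramethyl-1,3,2-dioxaborolan-2-yl)benzaldehyde | O=Cc1c(F)cc(cc1OC)B1OC(C)(C)C(C)(C)O1
F3 | step 17 | {2-[3,4-dimethoxy-5-(3,4,5-trimethoxyphenoxy)phenoxy]-3,4,5-trimethoxyphenyl}boronic acid | OB(O)c1cc(OC)c(OC)c(OC)c1Oc1cc(OC)c(OC)c(Oc2cc(OC)c(OC)c(OC)c2)c1
F4 | step 18 | octadecaacetate of 33 | CC(=O)Oc1cc(OC(C)=O)c(Oc2cc(OC(C)=O)c(OC(C)=O)c(Oc3cc(OC(C)=O)c(OC(C)=O)c(OC(C)=O)c3Oc3cc(OC(C)=O)c(Oc4cc(OC(C)=O)c(OC(C)=O)c(OC(C)=O)c4Oc4cc(OC(C)=O)c(OC(C)=O)c(Oc5cc(OC(C)=O)c(OC(C)=O)c(OC(C)=O)c5)c4)c(OC(C)=O)c3)c2)c(OC(C)=O)c1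
F5 | step 2 | 2,3,4-trimethoxyphenyl N,N-diethylcarbamate | CCN(CC)C(=O)Oc1ccc(OC)c(OC)c1OC
F6 | step 2 | 6-bromo-2,3,4-trimethoxyphenyl N,N-diethylcarbamate | CCN(CC)C(=O)Oc1c(Br)cc(OC)c(OC)c1OC
F0 | step 15 | none | none
A1 | alternative 1 | 3-ethoxy-2-methoxy-5-(2,4,6-trimethoxyphenoxy)phenol | CCOc1cc(Oc2c(OC)cc(OC)cc2OC)cc(O)c1OC
A2 | alternative 1 | 2-(ethynyloxy)-1,3,5-trimethoxybenzene | C#COc1c(OC)cc(OC)cc1OC
A3 | alternative 1 | 3-ethoxy-4-methoxycyclobut-2-en-1-one (racemic) | CCOC1=CC(=O)C1OC
A4 | alternative 2 | dimethyl 5-(3-bromo-4,5-dimethoxyphenoxy)-2,4,6-trihydroxybenzene-1,3-dicarboxylate | COC(=O)c1c(O)c(C(=O)OC)c(O)c(Oc2cc(OC)c(OC)c(Br)c2)c1O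
A5 | alternative 2 | dimethyl 2-(3-bromo-4,5-dimethoxyphenoxy)propanedioate | COC(=O)C(Oc1cc(OC)c(OC)c(Br)c1)C(=O)OC
A6 | alternative 2 | dimethyl 3-oxopentanedioate | COC(=O)CC(=O)CC(=O)OC
A7 | alternative 3 | 6-[2,3-dimethoxy-5-(2,4,6-trimethoxyphenoxy)phenoxy]-2,3,4-trimethoxyphenol (identical with 27) | Oc1c(OC)c(OC)c(OC)cc1Oc1cc(Oc2c(OC)cc(OC)cc2OC)cc(OC)c1OC
A8 | alternative 3 | dimethyl squarate (3,4-dimethoxycyclobut-3-ene-1,2-dione) | COC1=C(OC)C(=O)C1=O
A9 | alternative 3 | 4-{(Z)-2-[2,3-dimethoxy-5-(2,4,6-trimethoxyphenoxy)phenoxy]ethenyl}-2,3,4-trimethoxycyclobut-2-en-1-one (racemic) | COC1=C(OC)C(OC)(/C=C\Oc2cc(Oc3c(OC)cc(OC)cc3OC)cc(OC)c2OC)C1=O
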